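## Retrosynthetic overview

1. Last bond: acylation of the C6 hydroxyl of a macrocyclic hydroxy lactone with acetonide-protected (R)-2,3-dihydroxy-2-methylpropanoic acid (made from the (S)-lactic acid dioxolanone by Seebach alkylation), then acetonide hydrolysis.
2. Ten-membered ring (formed second): C6–C7 bond by a proposed catalytic, ligand-controlled intramolecular chromium carboxyallylation of an enal by a 3-(bromomethyl)butenolide. It sets C6 and C7 and turns the butenolide into the α-methylene lactone.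
3. Five-membered lactone (formed first, as a butenolide): ring-closing metathesis of the 2-(bromomethyl)acrylate of the C8 vinyl carbinol.
4. Acyclic chain: Negishi sp3–sp2 coupling at C3–C4 of a homoallylic iodide with a (Z)-alkenyl iodide made from but-2-yne-1,4-diol by directed trans-hydroalumination/iodination.
5. Homoallylic iodide: (R)-2-vinyloxirane (source of C8) plus acetylide, then zirconium-catalysed methylalumination/ethylene oxide for the E C1=C10 alkene.

Assumption: the SMILES is read as (6R,7R,8S,2'R) in germacrane numbering (C8 lactone carbinol, C6 ester carbinol, C1=C10 with C9 trans to C2, C4=C5 with C3 cis to C6, C15 = CH2OAc, C11=C13 methylene, C12 carbonyl, C14 methyl); these atom labels are used throughout.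

Assumption: of the two antipodes of the ligand in step 19, (S,S) is taken as the one that exposes the Si face of the aldehyde; should the first run show the reverse, the (R,R) ligand is used with nothing else changed.

Steps 1–4 make the iodide fragment, 5–7 the alkenyl iodide, 8–11 the side-chain acid, and 12–21 join them.

## Route

Step 1
Reactants: 1 (R)-2-vinyloxirane
Product: 2 (S)-hex-1-en-5-yn-3-ol
Conditions: LiC≡CH·H2NCH2CH2NH2 (1.5 equiv), DMSO, 0 °C to rt; aq. NH4Cl
Reagents that add atoms: lithium acetylide–ethylenediamine complex [Li]C#C.NCCN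
Why: Acetylide opens the terminal epoxide by SN2 attack at the unsubstituted carbon (epoxide alkynylation), so the stereocenter of 1 is carried over untouched and becomes C8 with the arrangement of the target.

Step 2
Reactants: 2 (S)-hex-1-en-5-yn-3-ol
Product: 3 (S)-tert-butyl(hex-1-en-5-yn-3-yloxy)dimethylsilane
Conditions: TBSCl, imidazole, DMF, rt
Reagents that add atoms: tert-butyldimethylsilyl chloride CC(C)(C)[Si](C)(C)Cl
Why: Imidazole-promoted silylation of the secondary alcohol (TBS protection) masks the C8 hydroxyl for the organometallic steps and leaves the stereocenter unchanged.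

Step 3
Reactants: 3 (S)-tert-butyl(hex-1-en-5-yn-3-yloxy)dimethylsilane
Product: 6 (3E,6S)-6-((tert-butyldimethylsilyl)oxy)-4-methylocta-3,7-dien-1-ol, via alkenylalane 4 (not isolated), via lithium alanate 5 (not isolated)
Conditions: Me3Al (2.5 equiv), Cp2ZrCl2 (0.25 equiv), CH2Cl2, 0 °C to rt; evaporate, hexane, n-BuLi, 0 °C; ethylene oxide, THF, −30 °C to rt; aq. NH4Cl
Reagents that add atoms: trimethylaluminium C[Al](C)C; ethylene oxide C1CO1
Why: Zirconium-catalysed syn-methylalumination of the terminal alkyne (Negishi carboalumination) puts the methyl on C10 and aluminium on C1 on the same side, and the derived alanate opens ethylene oxide with retention at the alkenyl carbon, which fixes the E geometry of C1=C10 (C9 trans to C2) and adds C2–C3 with a hydroxyl handle.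

Step 4
Reactants: 6 (3E,6S)-6-((tert-butyldimethylsilyl)oxy)-4-methylocta-3,7-dien-1-ol
Product: 7 tert-butyl{[(3S,5E)-8-iodo-5-methylocta-1,5-dien-3-yl]oxy}dimethylsilane
Conditions: I2, PPh3, imidazole, CH2Cl2, 0 °C
Reagents that add atoms: iodine [I][I]
Why: Phosphine/iodine activation converts the primary alcohol into the iodide by SN2 displacement (Appel-type iodination) without touching the silyl ether or the alkenes.

Step 5
Reactants: 8 but-2-yne-1,4-diol
Product: 9 4-((4-methoxybenzyl)oxy)but-2-yn-1-ol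
Conditions: 8 (3 equiv), NaH (1 equiv), PMBCl (1 equiv), Bu4NI (cat.), THF/DMF, 0 °C to rt
Reagents that add atoms: 4-methoxybenzyl chloride COc1ccc(CCl)cc1
Why: Williamson etherification of the monoalkoxide of an excess of the symmetric diol gives mainly the mono-PMB ether.

Step 6
Reactants: 9 4-((4-methoxybenzyl)oxy)but-2-yn-1-ol
Product: 11 (Z)-3-iodo-4-((4-methoxybenzyl)oxy)but-2-en-1-ol, via cyclic alkenylalanate 10 (not isolated)
Conditions: NaAlH2(OCH2CH2OMe)2 (1.5 equiv), THF, 0 °C; then I2, −78 to 0 °C; aq. Na2S2O3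
Reagents that add atoms: iodine [I][I]
Why: Alkoxide-directed trans-hydroalumination of the propargylic alcohol delivers hydride to C5 and aluminium to C4 inside a five-membered alanate that iodine cleaves with retention (hydroalumination–iodination), so iodine ends cis to the CH2OH carbon, which fixes the later C3/C6 cis relation of the C4=C5 alkene.

Step 7
Reactants: 11 (Z)-3-iodo-4-((4-methoxybenzyl)oxy)but-2-en-1-ol
Product: 12 (Z)-tert-butyl{[3-iodo-4-((4-methoxybenzyl)oxy)but-2-en-1-yl]oxy}dimethylsilane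
Conditions: TBSCl, imidazole, CH2Cl2, rt
Reagents that add atoms: tert-butyldimethylsilyl chloride CC(C)(C)[Si](C)(C)Cl
Why: Silylation of the primary allylic alcohol (TBS protection) removes the acidic proton before the organozinc coupling and leaves the alkenyl iodide geometry unchanged.

Step 8
Reactants: 13 (2S,5S)-2-(tert-butyl)-5-methyl-1,3-dioxolan-4-one
Product: 15 (2S,5R)-5-((benzyloxy)methyl)-2-(tert-butyl)-5-methyl-1,3-dioxolan-4-one, via lithium enolate 14 (not isolated)
Conditions: LiN(i-Pr)2, THF, −78 °C; then BnOCH2Cl, −78 to −30 °C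
Reagents that add atoms: benzyl chloromethyl ether ClCOCc1ccccc1
Why: The planar dioxolanone enolate keeps only the tert-butyl acetal stereocenter, which forces benzyloxymethylation from the opposite face (Seebach self-regeneration of stereocentres, enolate alkylation), so the new carbon takes the place of the former hydrogen and the quaternary centre has the arrangement of the (R)-2,3-dihydroxy-2-methylpropanoate of the target.

Step 9
Reactants: 15 (2S,5R)-5-((benzyloxy)methyl)-2-(tert-butyl)-5-methyl-1,3-dioxolan-4-one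
Product: 16 (2S,5R)-2-(tert-butyl)-5-(hydroxymethyl)-5-methyl-1,3-dioxolan-4-one
Conditions: H2 (1 atm), 10% Pd/C, EtOAc, rt
Reagents that add atoms: none
Why: Hydrogenolysis cleaves only the benzyl ether, which must go here because it could not be removed later in the presence of the alkenes.

Step 10
Reactants: 16 (2S,5R)-2-(tert-butyl)-5-(hydroxymethyl)-5-methyl-1,3-dioxolan-4-one
Product: 18 methyl (R)-2,2,4-trimethyl-1,3-dioxolane-4-carboxylate, via diol methyl ester 17 (not isolated)
Conditions: TsOH·H2O (5 mol %), MeOH, 50 °C; evaporate; Me2C(OMe)2, acetone, rt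
Reagents that add atoms: methanol CO; 2,2-dimethoxypropane COC(C)(C)OC
Why: Acid-catalysed methanolysis opens the acylal to the methyl ester and the freed 1,2-diol is then tied up as its acetonide by transacetalisation, neither event touching the quaternary stereocenter.

Step 11
Reactants: 18 methyl (R)-2,2,4-trimethyl-1,3-dioxolane-4-carboxylate
Product: 19 (R)-2,2,4-trimethyl-1,3-dioxolane-4-carboxylic acid
Conditions: LiOH, THF/H2O, 0 °C to rt; then 1 M HCl to pH 3 at 0 °C
Reagents that add atoms: lithium hydroxide [Li+].[OH-]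
Why: Saponification of the methyl ester gives the acid, and brief cold acidification keeps the acetonide.

Step 12
Reactants: 7 tert-butyl{[(3S,5E)-8-iodo-5-methylocta-1,5-dien-3-yl]oxy}dimethylsilane; 12 (Z)-tert-butyl{[3-iodo-4-((4-methoxybenzyl)oxy)but-2-en-1-yl]oxy}dimethylsilane
Product: 21 (3S,5E,9E)-3,11-bis((tert-butyldimethylsilyl)oxy)-9-{[(4-methoxybenzyl)oxy]methyl}-5-methylundeca-1,5,9-triene, via alkylzinc iodide 20 (not isolated)
Conditions: 7, Zn dust (I2-activated), DMA, 40 °C; then 12, Pd(PPh3)4 (5 mol %), THF/DMA, 45 °C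
Reagents that add atoms: none
Why: Zinc insertion into the primary iodide and palladium-catalysed sp3–sp2 cross-coupling (Negishi coupling) join C3 to C4 with retention of the alkenyl iodide geometry, so C3 is cis to C6 as the target requires.

Step 13
Reactants: 21 (3S,5E,9E)-3,11-bis((tert-butyldimethylsilyl)oxy)-9-{[(4-methoxybenzyl)oxy]methyl}-5-methylundeca-1,5,9-triene
Product: 22 [(3S,5E,9E)-3,11-bis((tert-butyldimethylsilyl)oxy)-5-methylundeca-1,5,9-trien-9-yl]methanol
Conditions: DDQ, CH2Cl2/pH 7 phosphate buffer (10:1), 0 °C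
Reagents that add atoms: none
Why: DDQ oxidises only the electron-rich PMB ether (oxidative debenzylation) at buffered pH, freeing the C15 hydroxyl while both silyl ethers stay.

Step 14
Reactants: 22 [(3S,5E,9E)-3,11-bis((tert-butyldimethylsilyl)oxy)-5-methylundeca-1,5,9-trien-9-yl]methanol
Product: 23 [(3S,5E,9E)-3,11-bis((tert-butyldimethylsilyl)oxy)-5-methylundeca-1,5,9-trien-9-yl]methyl acetate
Conditions: Ac2O, pyridine, DMAP (cat.), CH2Cl2, 0 °C
Reagents that add atoms: acetic anhydride CC(=O)OC(C)=O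
Why: DMAP-catalysed acetylation of the only free hydroxyl installs the C15 acetate of the target.

Step 15
Reactants: 23 [(3S,5E,9E)-3,11-bis((tert-butyldimethylsilyl)oxy)-5-methylundeca-1,5,9-trien-9-yl]methyl acetate
Product: 24 [(3S,5E,9E)-3,11-dihydroxy-5-methylundeca-1,5,9-trien-9-yl]methyl acetate
Conditions: HF·pyridine, pyridine, THF, 0 °C to rt
Reagents that add atoms: none
Why: Fluoride cleaves both Si–O bonds (desilylation) under buffered conditions that leave the acetate, which cannot migrate because C15 is trans to C6.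

Step 16
Reactants: 24 [(3S,5E,9E)-3,11-dihydroxy-5-methylundeca-1,5,9-trien-9-yl]methyl acetate
Product: 25 (2E,6E,9S)-3-(acetoxymethyl)-9-hydroxy-7-methylundeca-2,6,10-trienal
Conditions: TEMPO (10 mol %), PhI(OAc)2 (1.1 equiv), CH2Cl2, rt
Reagents that add atoms: none
Why: The oxoammonium salt from TEMPO oxidises the unhindered primary allylic alcohol much faster than the secondary one (TEMPO/PhI(OAc)2 oxidation) and does not isomerise the neral-type enal, whose CHO stays cis to the C3 chain.

Step 17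
Reactants: 25 (2E,6E,9S)-3-(acetoxymethyl)-9-hydroxy-7-methylundeca-2,6,10-trienal; 26 2-(bromomethyl)acrylic acid
Product: 27 (3S,5E,9E)-9-(acetoxymethyl)-5-methyl-11-oxoundeca-1,5,9-trien-3-yl 2-(bromomethyl)acrylate
Conditions: DCC, DMAP (5 mol %), CH2Cl2, −10 °C
Reagents that add atoms: none
Why: Carbodiimide activation (Steglich esterification) acylates the only free hydroxyl at C8 with retention, the low DMAP loading and temperature limiting attack on the allylic bromide.

Step 18
Reactants: 27 (3S,5E,9E)-9-(acetoxymethyl)-5-methyl-11-oxoundeca-1,5,9-trien-3-yl 2-(bromomethyl)acrylate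
Product: 28 (2E,6E)-3-(acetoxymethyl)-8-[(2S)-4-(bromomethyl)-5-oxo-2,5-dihydrofuran-2-yl]-7-methylocta-2,6-dienal
Conditions: second-generation Hoveyda–Grubbs catalyst [RuCl2(H2IMes)(=CH-C6H4-2-O-i-Pr)] (10 mol %), 1,4-benzoquinone (20 mol %), CH2Cl2 (5 mM), 40 °C
Reagents that add atoms: none
Why: Ring-closing metathesis between the C8 vinyl group and the acrylate closes the five-membered butenolide, by far the fastest closure open to the ruthenium alkylidene, while the conjugated enal and the trisubstituted alkenes do not take part.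

Step 19
Reactants: 28 (2E,6E)-3-(acetoxymethyl)-8-[(2S)-4-(bromomethyl)-5-oxo-2,5-dihydrofuran-2-yl]-7-methylocta-2,6-dienal
Product: 29 [(3aS,4R,5E,9E,11aS)-4-hydroxy-10-methyl-3-methylidene-2-oxo-2,3,3a,4,7,8,11,11a-octahydrocyclodeca[b]furan-6-yl]methyl acetate
Conditions: CrCl2 (15 mol %), 3,6-di-tert-butyl-1,8-bis[(4S)-4-isopropyl-4,5-dihydrooxazol-2-yl]-9H-carbazole (18 mol %), 1,8-bis(dimethylamino)naphthalene (18 mol %), Mn powder (2 equiv), Cp2ZrCl2 (1.1 equiv), THF/MeCN, rt, 28 added over 12 h (final 2 mM); aq. NH4Cl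
Reagents that add atoms: none
Why: Proposed new method: a catalytic, ligand-controlled intramolecular Nozaki–Hiyama-type carboxyallylation in which divalent chromium bound to the anionic tridentate bis(oxazolinyl)carbazolide reduces the allylic bromide of 28 to a trivalent allylchromium whose geometry is locked by the butenolide ring (C8 necessarily trans to the CH2–Cr carbon), the enal then binds chromium and is attacked at C7 through a closed six-membered chair so that the locked geometry gives the anti C6/C7 pair while the oxazoline substituents expose only the Si face of the aldehyde (6R and 7R in the target's sense, which with the existing 8S is the trans-fused lactone with the exocyclic methylene restored), Cp2ZrCl2 takes the alkoxide off chromium, Mn returns trivalent chromium to the divalent state, and slow addition at 2 mM favours ring closure over dimerisation; the closest known reaction types are the intermolecular chromium-catalysed enantioselective 2-(alkoxycarbonyl)allylation of aldehydes, the zinc-mediated Barbier reaction of 3-(bromomethyl)furan-2(5H)-ones and the stoichiometric CrCl2-mediated macrocyclic carboxyallylation to ten-membered germacranolides, none of which combines catalyst control, a cyclic allyl donor and ring closure.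

Step 20
Reactants: 29 [(3aS,4R,5E,9E,11aS)-4-hydroxy-10-methyl-3-methylidene-2-oxo-2,3,3a,4,7,8,11,11a-octahydrocyclodeca[b]furan-6-yl]methyl acetate; 19 (R)-2,2,4-trimethyl-1,3-dioxolane-4-carboxylic acid
Product: 31 (3aR,4R,5E,9E,11aS)-6-(acetoxymethyl)-10-methyl-3-methylidene-2-oxo-2,3,3a,4,7,8,11,11a-octahydrocyclodeca[b]furan-4-yl (R)-2,2,4-trimethyl-1,3-dioxolane-4-carboxylate, via mixed anhydride 30 (not isolated)
Conditions: 19, 2,4,6-trichlorobenzoyl chloride, Et3N, toluene, rt; then 29, DMAP, toluene, rt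
Reagents that add atoms: none
Why: DMAP attacks the mixed anhydride only at the less hindered aliphatic carbonyl and the acylpyridinium acylates the hindered secondary C6 alcohol (Yamaguchi esterification) with retention at C6 and at the quaternary centre.

Step 21
Reactants: 31 (3aR,4R,5E,9E,11aS)-6-(acetoxymethyl)-10-methyl-3-methylidene-2-oxo-2,3,3a,4,7,8,11,11a-octahydrocyclodeca[b]furan-4-yl (R)-2,2,4-trimethyl-1,3-dioxolane-4-carboxylate
Product: 32 (3aR,4R,5E,9E,11aS)-6-(acetoxymethyl)-10-methyl-3-methylidene-2-oxo-2,3,3a,4,7,8,11,11a-octahydrocyclodeca[b]furan-4-yl (R)-2,3-dihydroxy-2-methylpropanoate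
Conditions: AcOH/THF/H2O (3:1:1), 35 °C
Reagents that add atoms: none
Why: Mild aqueous acid hydrolyses the terminal acetonide (acetal hydrolysis) faster than it can ionise the allylic esters or protonate the trisubstituted alkenes, liberating the diol of the target.

## Compound list

1 | (R)-2-vinyloxirane | C=C[C@@H]1CO1 | starting material
2 | (S)-hex-1-en-5-yn-3-ol | C=C[C@@H](O)CC#C | intermediate
3 | (S)-tert-butyl(hex-1-en-5-yn-3-yloxy)dimethylsilane | C=C[C@@H](O[Si](C)(C)C(C)(C)C)CC#C | intermediate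
4 | [(1E,4S)-4-((tert-butyldimethylsilyl)oxy)-2-methylhexa-1,5-dien-1-yl]dimethylalane | C=C[C@@H](O[Si](C)(C)C(C)(C)C)C/C(C)=C/[Al](C)C | intermediate
5 | lithium butyl[(1E,4S)-4-((tert-butyldimethylsilyl)oxy)-2-methylhexa-1,5-dien-1-yl]dimethylalanate | C=C[C@@H](O[Si](C)(C)C(C)(C)C)C/C(C)=C/[Al-](C)(C)CCCC.[Li+] | intermediate
6 | (3E,6S)-6-((tert-butyldimethylsilyl)oxy)-4-methylocta-3,7-dien-1-ol | C=C[C@@H](O[Si](C)(C)C(C)(C)C)C/C(C)=C/CCO | intermediate
7 | tert-butyl{[(3S,5E)-8-iodo-5-methylocta-1,5-dien-3-yl]oxy}dimethylsilane | C=C[C@@H](O[Si](C)(C)C(C)(C)C)C/C(C)=C/CCI | intermediate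
8 | but-2-yne-1,4-diol | OCC#CCO | starting material
9 | 4-((4-methoxybenzyl)oxy)but-2-yn-1-ol | OCC#CCOCc1ccc(OC)cc1 | intermediate
10 | sodium 2,2-bis(2-methoxyethoxy)-3-{[(4-methoxybenzyl)oxy]methyl}-2,5-dihydro-1,2-oxaluminol-2-uide | [Na+].COCCO[Al-]1(OCCOC)OCC=C1COCc1ccc(OC)cc1 | intermediate
11 | (Z)-3-iodo-4-((4-methoxybenzyl)oxy)but-2-en-1-ol | OC/C=C(\I)COCc1ccc(OC)cc1 | intermediate
12 | (Z)-tert-butyl{[3-iodo-4-((4-methoxybenzyl)oxy)but-2-en-1-yl]oxy}dimethylsilane | CC(C)(C)[Si](C)(C)OC/C=C(\I)COCc1ccc(OC)cc1 | intermediate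
13 | (2S,5S)-2-(tert-butyl)-5-methyl-1,3-dioxolan-4-one | C[C@@H]1O[C@H](C(C)(C)C)OC1=O | starting material
14 | lithium (2S)-2-(tert-butyl)-5-methyl-1,3-dioxol-4-olate | CC1=C([O-])O[C@@H](C(C)(C)C)O1.[Li+] | intermediate
15 | (2S,5R)-5-((benzyloxy)methyl)-2-(tert-butyl)-5-methyl-1,3-dioxolan-4-one | C[C@]1(COCc2ccccc2)O[C@H](C(C)(C)C)OC1=O | intermediate
16 | (2S,5R)-2-(tert-butyl)-5-(hydroxymethyl)-5-methyl-1,3-dioxolan-4-one | C[C@]1(CO)O[C@H](C(C)(C)C)OC1=O | intermediate
17 | methyl (R)-2,3-dihydroxy-2-methylpropanoate | COC(=O)[C@](C)(O)CO | intermediate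
18 | methyl (R)-2,2,4-trimethyl-1,3-dioxolane-4-carboxylate | COC(=O)[C@@]1(C)COC(C)(C)O1 | intermediate
19 | (R)-2,2,4-trimethyl-1,3-dioxolane-4-carboxylic acid | OC(=O)[C@@]1(C)COC(C)(C)O1 | intermediate
20 | [(3E,6S)-6-((tert-butyldimethylsilyl)oxy)-4-methylocta-3,7-dien-1-yl]zinc iodide | C=C[C@@H](O[Si](C)(C)C(C)(C)C)C/C(C)=C/CC[Zn]I | intermediate
21 | (3S,5E,9E)-3,11-bis((tert-butyldimethylsilyl)oxy)-9-{[(4-methoxybenzyl)oxy]methyl}-5-methylundeca-1,5,9-triene | C=C[C@@H](O[Si](C)(C)C(C)(C)C)C/C(C)=C/CC/C(COCc1ccc(OC)cc1)=C\CO[Si](C)(C)C(C)(C)C | intermediate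
22 | [(3S,5E,9E)-3,11-bis((tert-butyldimethylsilyl)oxy)-5-methylundeca-1,5,9-trien-9-yl]methanol | C=C[C@@H](O[Si](C)(C)C(C)(C)C)C/C(C)=C/CC/C(CO)=C\CO[Si](C)(C)C(C)(C)C | intermediate
23 | [(3S,5E,9E)-3,11-bis((tert-butyldimethylsilyl)oxy)-5-methylundeca-1,5,9-trien-9-yl]methyl acetate | C=C[C@@H](O[Si](C)(C)C(C)(C)C)C/C(C)=C/CC/C(COC(C)=O)=C\CO[Si](C)(C)C(C)(C)C | intermediate
24 | [(3S,5E,9E)-3,11-dihydroxy-5-methylundeca-1,5,9-trien-9-yl]methyl acetate | C=C[C@@H](O)C/C(C)=C/CC/C(COC(C)=O)=C\CO | intermediate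
25 | (2E,6E,9S)-3-(acetoxymethyl)-9-hydroxy-7-methylundeca-2,6,10-trienal | C=C[C@@H](O)C/C(C)=C/CC/C(COC(C)=O)=C\C=O | intermediate
26 | 2-(bromomethyl)acrylic acid | C=C(CBr)C(=O)O | starting material
27 | (3S,5E,9E)-9-(acetoxymethyl)-5-methyl-11-oxoundeca-1,5,9-trien-3-yl 2-(bromomethyl)acrylate | C=C[C@@H](OC(=O)C(=C)CBr)C/C(C)=C/CC/C(COC(C)=O)=C\C=O | intermediate
28 | (2E,6E)-3-(acetoxymethyl)-8-[(2S)-4-(bromomethyl)-5-oxo-2,5-dihydrofuran-2-yl]-7-methylocta-2,6-dienal | BrCC1=C[C@H](C/C(C)=C/CC/C(COC(C)=O)=C\C=O)OC1=O | intermediate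
29 | [(3aS,4R,5E,9E,11aS)-4-hydroxy-10-methyl-3-methylidene-2-oxo-2,3,3a,4,7,8,11,11a-octahydrocyclodeca[b]furan-6-yl]methyl acetate (6R,7S,8S in germacrane numbering; the 3a descriptor reads S only because the free hydroxyl lowers the rank of C4) | C=C1C(=O)O[C@H]2C/C(C)=C/CC/C(COC(C)=O)=C\[C@@H](O)[C@H]12 | intermediate
30 | (R)-2,2,4-trimethyl-1,3-dioxolane-4-carboxylic 2,4,6-trichlorobenzoic anhydride | O=C(OC(=O)[C@@]1(C)COC(C)(C)O1)c1c(Cl)cc(Cl)cc1Cl | intermediate
31 | (3aR,4R,5E,9E,11aS)-6-(acetoxymethyl)-10-methyl-3-methylidene-2-oxo-2,3,3a,4,7,8,11,11a-octahydrocyclodeca[b]furan-4-yl (R)-2,2,4-trimethyl-1,3-dioxolane-4-carboxylate | C=C1C(=O)O[C@H]2C/C(C)=C/CC/C(COC(C)=O)=C\[C@@H](OC(=O)[C@@]3(C)COC(C)(C)O3)[C@H]12 | intermediate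
32 | (3aR,4R,5E,9E,11aS)-6-(acetoxymethyl)-10-methyl-3-methylidene-2-oxo-2,3,3a,4,7,8,11,11a-octahydrocyclodeca[b]furan-4-yl (R)-2,3-dihydroxy-2-methylpropanoate (CNP0426025.2) | C=C1C(=O)O[C@H]2C/C(C)=C/CC/C(COC(C)=O)=C\[C@@H](OC(=O)[C@](C)(O)CO)[C@H]12 | target

## Step count and risk

Total step count: 21. Longest linear sequence: 14 steps (1–4, then 12–21, from 1).

The three steps most likely to fail:

**Step 19 (the new macro-allylation; ring, C6 and C7).** Risks are oligomerisation, a mismatched catalyst/substrate pair, or the cis-fused lactone. The fallback closes the ring at C4=C5 instead, by the known order of intermolecular Barbier reaction then ring-closing metathesis. It sets out from iodide 7 and comes back at 29. Zinc reagent 20, made as in step 12, is coupled under Pd(PPh3)4 with (2-bromoallyloxy)(tert-butyl)dimethylsilane to give (3S,5E)-3-((tert-butyldimethylsilyl)oxy)-9-(((tert-butyldimethylsilyl)oxy)methyl)-5-methyldeca-1,5,9-triene F1. HF·pyridine gives (3S,5E)-9-(hydroxymethyl)-5-methyldeca-1,5,9-trien-3-ol F2, and AcCl with 2,4,6-collidine at −78 °C acetylates only the primary hydroxyl to give (5E,8S)-8-hydroxy-6-methyl-2-methylidenedeca-5,9-dien-1-yl acetate F3. Esterification with 26 (DCC, DMAP) gives (3S,5E)-9-(acetoxymethyl)-5-methyldeca-1,5,9-trien-3-yl 2-(bromomethyl)acrylate F4, and metathesis as in step 18 gives (5E)-7-[(2S)-4-(bromomethyl)-5-oxo-2,5-dihydrofuran-2-yl]-6-methyl-2-methylidenehept-5-en-1-yl acetate F5. Zinc dust and acrolein in THF/aq. NH4Cl then give (5E)-7-[(2S,3S)-3-[(1R)-1-hydroxyprop-2-en-1-yl]-4-methylidene-5-oxooxolan-2-yl]-6-methyl-2-methylidenehept-5-en-1-yl acetate F6; in this known intermolecular Barbier reaction of bromolactones, attack anti to the C8 substituent sets C7 trans to C8 and the chair sets the anti C6 carbinol. Finally, ring-closing metathesis of the C5 vinyl group onto the C4 methylidene (second-generation Grubbs catalyst [RuCl2(H2IMes)(PCy3)(=CHPh)], 1 mM toluene, 80 °C) closes the ten-membered ring with the ring-cis C4=C5 geometry that a ring of this size enforces and gives 29.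

**Step 18 (metathesis of an acrylate that carries an allylic bromide, next to an enal).** The fallback takes the bromide out of the metathesis step and introduces it afterwards. It sets out from 25 and comes back at 28. 25 is esterified (DCC, DMAP) with 2-{[(tert-butyldimethylsilyl)oxy]methyl}acrylic acid to give (3S,5E,9E)-9-(acetoxymethyl)-5-methyl-11-oxoundeca-1,5,9-trien-3-yl 2-{[(tert-butyldimethylsilyl)oxy]methyl}acrylate F7. Metathesis with the catalyst of step 18 gives (2E,6E)-3-(acetoxymethyl)-8-[(2S)-4-{[(tert-butyldimethylsilyl)oxy]methyl}-5-oxo-2,5-dihydrofuran-2-yl]-7-methylocta-2,6-dienal F8. HF·pyridine gives (2E,6E)-3-(acetoxymethyl)-8-[(2S)-4-(hydroxymethyl)-5-oxo-2,5-dihydrofuran-2-yl]-7-methylocta-2,6-dienal F9, and CBr4/PPh3 (CH2Cl2, 0 °C) converts it into 28.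

**Step 21 (acid on a germacradiene that can cyclise transannularly, with a neighbouring lactone that can migrate).** The fallback replaces the acid-labile acetal by silyl ethers removed with fluoride. It sets out from 16 and 29 and comes back at 32. Methanolysis of 16 as in step 10 is stopped at diol ester 17, which is isolated. Et3SiOTf/2,6-lutidine gives methyl (R)-2-methyl-2,3-bis((triethylsilyl)oxy)propanoate F10, and Me3SnOH (1,2-dichloroethane, 70 °C) gives (R)-2-methyl-2,3-bis((triethylsilyl)oxy)propanoic acid F11. Activation with 2,4,6-trichlorobenzoyl chloride/Et3N gives (R)-2-methyl-2,3-bis((triethylsilyl)oxy)propanoic 2,4,6-trichlorobenzoic anhydride F12, which with DMAP acylates 29 to give (3aR,4R,5E,9E,11aS)-6-(acetoxymethyl)-10-methyl-3-methylidene-2-oxo-2,3,3a,4,7,8,11,11a-octahydrocyclodeca[b]furan-4-yl (R)-2-methyl-2,3-bis((triethylsilyl)oxy)propanoate F13. HF·pyridine buffered with pyridine (THF, 0 °C) then removes both silyl groups and gives 32.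

## Further compounds

F1 | step 19 | (3S,5E)-3-((tert-butyldimethylsilyl)oxy)-9-(((tert-butyldimethylsilyl)oxy)methyl)-5-methyldeca-1,5,9-triene | C=C[C@@H](O[Si](C)(C)C(C)(C)C)C/C(C)=C/CCC(=C)CO[Si](C)(C)C(C)(C)C
F2 | step 19 | (3S,5E)-9-(hydroxymethyl)-5-methyldeca-1,5,9-trien-3-ol | C=C[C@@H](O)C/C(C)=C/CCC(=C)CO
F3 | step 19 | (5E,8S)-8-hydroxy-6-methyl-2-methylidenedeca-5,9-dien-1-yl acetate | C=C[C@@H](O)C/C(C)=C/CCC(=C)COC(C)=O
F4 | step 19 | (3S,5E)-9-(acetoxymethyl)-5-methyldeca-1,5,9-trien-3-yl 2-(bromomethyl)acrylate | C=C[C@@H](OC(=O)C(=C)CBr)C/C(C)=C/CCC(=C)COC(C)=O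
F5 | step 19 | (5E)-7-[(2S)-4-(bromomethyl)-5-oxo-2,5-dihydrofuran-2-yl]-6-methyl-2-methylidenehept-5-en-1-yl acetate | BrCC1=C[C@H](C/C(C)=C/CCC(=C)COC(C)=O)OC1=O
F6 | step 19 | (5E)-7-[(2S,3S)-3-[(1R)-1-hydroxyprop-2-en-1-yl]-4-methylidene-5-oxooxolan-2-yl]-6-methyl-2-methylidenehept-5-en-1-yl acetate | C=C[C@@H](O)[C@@H]1C(=C)C(=O)O[C@H]1C/C(C)=C/CCC(=C)COC(C)=O
F7 | step 18 | (3S,5E,9E)-9-(acetoxymethyl)-5-methyl-11-oxoundeca-1,5,9-trien-3-yl 2-{[(tert-butyldimethylsilyl)oxy]methyl}acrylate | C=C[C@@H](OC(=O)C(=C)CO[Si](C)(C)C(C)(C)C)C/C(C)=C/CC/C(COC(C)=O)=C\C=O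
F8 | step 18 | (2E,6E)-3-(acetoxymethyl)-8-[(2S)-4-{[(tert-butyldimethylsilyl)oxy]methyl}-5-oxo-2,5-dihydrofuran-2-yl]-7-methylocta-2,6-dienal | CC(C)(C)[Si](C)(C)OCC1=C[C@H](C/C(C)=C/CC/C(COC(C)=O)=C\C=O)OC1=O
F9 | step 18 | (2E,6E)-3-(acetoxymethyl)-8-[(2S)-4-(hydroxymethyl)-5-oxo-2,5-dihydrofuran-2-yl]-7-methylocta-2,6-dienal | OCC1=C[C@H](C/C(C)=C/CC/C(COC(C)=O)=C\C=O)OC1=O
F10 | step 21 | methyl (R)-2-methyl-2,3-bis((triethylsilyl)oxy)propanoate | COC(=O)[C@](C)(O[Si](CC)(CC)CC)CO[Si](CC)(CC)CC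
F11 | step 21 | (R)-2-methyl-2,3-bis((triethylsilyl)oxy)propanoic acid | OC(=O)[C@](C)(O[Si](CC)(CC)CC)CO[Si](CC)(CC)CC
F12 | step 21 | (R)-2-methyl-2,3-bis((triethylsilyl)oxy)propanoic 2,4,6-trichlorobenzoic anhydride | O=C(OC(=O)[C@](C)(O[Si](CC)(CC)CC)CO[Si](CC)(CC)CC)c1c(Cl)cc(Cl)cc1Cl
F13 | step 21 | (3aR,4R,5E,9E,11aS)-6-(acetoxymethyl)-10-methyl-3-methylidene-2-oxo-2,3,3a,4,7,8,11,11a-octahydrocyclodeca[b]furan-4-yl (R)-2-methyl-2,3-bis((triethylsilyl)oxy)propanoate | C=C1C(=O)O[C@H]2C/C(C)=C/CC/C(COC(C)=O)=C\[C@@H](OC(=O)[C@](C)(O[Si](CC)(CC)CC)CO[Si](CC)(CC)CC)[C@H]12
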